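**Plan**

Numbering: ring A (tetronic acid) = O1, C2 (lactone C=O), C3 (bearing CH3), C4 (enol C-OH), C5. The chain is C6 to C18, with CH3 on C7, C11 and C15 and the diene C8=C9-C10=C11. Ring B is the 3-furyl group on C18.
Enabling feature: in ring A the adjacent oxygen-bearing carbons C4 and C5 and the segment O1-C2(=O)-C3(CH3) correspond atom for atom to an isocyanide carbon, an aldehyde carbon and propanoic acid.
Cuts: C3-C4 (Dieckmann); then C4-C5 and O1-C2 together (Passerini); then C9-C10 and C11-CH3 (carboalumination and alkenyl-alkenyl coupling), C8=C9 (Takai), C18-ring B (Negishi) and C12-C13 (propargylation).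
Forward: ring B is bought as 3-bromofuran. Fragment A (C10-C18 alkyne) and fragment B (C5-C9 alkenyl iodide) are joined to the full chain, the five atoms of ring A are laid down open-chain in one step, and ring A closes last.
Stereochemistry: C15 comes from (S)-citronellyl bromide, C7 from the (R)-methylsuccinic half ester and C5 from the chiral phosphoric acid. The C10=C11 geometry comes from syn-carboalumination and the C8=C9 geometry from the Takai reaction; both are retained in the coupling.

Key step: step 11

Assumption: one enantiomer of TRIP is taken to direct the isocyanide to the Si face of C5. Both are equally available; a trial on 19 shows which one does so, and the route is written for it.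

**Step 1**
Reactants: 1 (S)-citronellyl bromide [(6S)-8-bromo-2,6-dimethyloct-2-ene]; 2 1-(trimethylsilyl)propyne
Product: 4 [(6R)-6,10-dimethylundec-9-en-1-yn-1-yl]trimethylsilane, via lithiated silylpropyne 3 (not isolated)
Conditions: 2, n-BuLi, THF, −78 to −20 °C; then 1, DMPU, −78 °C to rt
Reagents that add atoms: none
Why: Propargylic lithiation of a 1-silylpropyne and SN2 alkylation of a primary bromide is a standard three-carbon alkyne homologation that forms C12-C13; the silyl cap blocks the acetylenic position and C15 is not touched (its descriptor changes only through the CIP ranking).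

**Step 2**
Reactants: 4 [(6R)-6,10-dimethylundec-9-en-1-yn-1-yl]trimethylsilane
Product: 6 (4R)-4-methyl-9-(trimethylsilyl)non-8-yn-1-ol, via aldehyde 5 (not isolated)
Conditions: O3, CH2Cl2/MeOH, −78 °C (Sudan Red 7B end point); then NaBH4, −78 to 0 °C
Reagents that add atoms: ozone, [O-][O+]=O
Why: In this ozonolysis with reductive work-up, ozone attacks the electron-rich trisubstituted alkene far faster than the silyl-capped alkyne, the dye end point guards against over-oxidation, and the short cold borohydride treatment should leave the alkynylsilane intact.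

**Step 3**
Reactants: 6 (4R)-4-methyl-9-(trimethylsilyl)non-8-yn-1-ol
Product: 7 [(6R)-9-iodo-6-methylnon-1-yn-1-yl]trimethylsilane
Conditions: I2, PPh3, imidazole, CH2Cl2, 0 °C to rt
Reagents that add atoms: iodine, II
Why: In this Appel-type iodination the phosphorus-activated primary hydroxyl is displaced by iodide in an SN2 process under essentially neutral conditions that spare the alkynylsilane.

**Step 4**
Reactants: 7 [(6R)-9-iodo-6-methylnon-1-yn-1-yl]trimethylsilane; 8 3-bromofuran
Product: 10 [(6S)-9-(furan-3-yl)-6-methylnon-1-yn-1-yl]trimethylsilane, via alkylzinc iodide 9 (not isolated)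
Conditions: Zn dust, LiCl, THF, 40 °C; then 8, Pd(OAc)2 (2 mol %), SPhos (4 mol %), THF, rt to 50 °C
Reagents that add atoms: none
Why: LiCl-assisted zinc insertion into a primary iodide followed by Negishi sp3-sp2 cross-coupling forms C18-ring B; primary alkylzinc halides couple with heteroaryl bromides under palladium/biarylphosphine catalysis without chain walking, and the positionally unstable 3-lithiofuran is avoided.

**Step 5**
Reactants: 10 [(6S)-9-(furan-3-yl)-6-methylnon-1-yn-1-yl]trimethylsilane
Product: 11 3-[(4R)-4-methylnon-8-yn-1-yl]furan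
Conditions: K2CO3 (0.2 equiv), MeOH, rt
Reagents that add atoms: none
Why: In this base-catalysed protodesilylation of an alkynylsilane, methoxide attacks silicon and methanol protonates the acetylide, and nothing else in 10 is base-labile.

**Step 6**
Reactants: 12 (2R)-4-methoxy-2-methyl-4-oxobutanoic acid
Product: 13 methyl (3R)-4-hydroxy-3-methylbutanoate
Conditions: BH3·SMe2, THF, −10 to 0 °C; MeOH quench
Reagents that add atoms: none
Why: Borane reduces a free carboxylic acid much faster than a methyl ester, C7 is not involved, and the hydroxy ester is kept cold and neutral and carried on at once so that it does not lactonise.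

**Step 7**
Reactants: 13 methyl (3R)-4-hydroxy-3-methylbutanoate
Product: 14 methyl (3R)-3-methyl-4-oxobutanoate
Conditions: TEMPO (10 mol %), PhI(OAc)2, CH2Cl2, 0 °C to rt
Reagents that add atoms: none
Why: The TEMPO/PhI(OAc)2 oxidation of a primary alcohol stops at the aldehyde and needs no base, so the now alpha-positioned C7 centre should not epimerise.

**Step 8**
Reactants: 14 methyl (3R)-3-methyl-4-oxobutanoate
Product: 15 methyl (3R,4E)-5-iodo-3-methylpent-4-enoate
Conditions: CrCl2, CHI3, THF/1,4-dioxane, 0 °C to rt, dark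
Reagents that add atoms: iodoform, IC(I)I
Why: In the Takai olefination the geminal dichromium carbenoid from iodoform adds to the aldehyde and eliminates to the E-alkenyl iodide (C8=C9); the non-basic medium preserves C7 and leaves the ester alone.

**Step 9**
Reactants: 11 3-[(4R)-4-methylnon-8-yn-1-yl]furan; 15 methyl (3R,4E)-5-iodo-3-methylpent-4-enoate
Product: 17 methyl (3R,4E,6E,11R)-14-(furan-3-yl)-3,7,11-trimethyltetradeca-4,6-dienoate, via alkenylalane 16 (not isolated)
Conditions: 11, Me3Al, Cp2ZrCl2 (20 mol %), CH2Cl2, 0 °C to rt; volatiles removed; then 15, ZnCl2 (0.5 equiv, co-catalyst), Pd(PPh3)4 (5 mol %), THF, rt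
Reagents that add atoms: trimethylaluminium, C[Al](C)C
Why: Zirconium-catalysed syn-carboalumination places CH3 on C11 and aluminium on C10 on the same side, and the Negishi alkenyl-alkenyl cross-coupling forms C9-C10 with retention at both partners, so the E,E-diene geometry follows from 16 and 15; esters are tolerated in this tandem process.

**Step 10**
Reactants: 17 methyl (3R,4E,6E,11R)-14-(furan-3-yl)-3,7,11-trimethyltetradeca-4,6-dienoate
Product: 19 (3R,4E,6E,11R)-14-(furan-3-yl)-3,7,11-trimethyltetradeca-4,6-dienal, via aluminium hemiacetal 18 (not isolated)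
Conditions: i-Bu2AlH (1.1 equiv), CH2Cl2, −78 °C; MeOH, then aq. potassium sodium tartrate
Reagents that add atoms: none
Why: In this partial ester reduction with i-Bu2AlH at −78 °C, hemiacetal 18 does not collapse, so no second hydride is delivered and the aldehyde appears only on quenching; C7 is beta to the carbonyl and cannot epimerise.

**Step 11**
Reactants: 19 (3R,4E,6E,11R)-14-(furan-3-yl)-3,7,11-trimethyltetradeca-4,6-dienal; 20 propanoic acid; 21 4-methoxyphenyl isocyanide
Product: 23 (2R,4R,5E,7E,12R)-15-(furan-3-yl)-1-(4-methoxyanilino)-4,8,12-trimethyl-1-oxopentadeca-5,7-dien-2-yl propanoate, via acyl imidate 22 (not isolated)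
Conditions: the appropriate enantiomer of TRIP [3,3'-bis(2,4,6-triisopropylphenyl)-1,1'-binaphthyl-2,2'-diyl hydrogen phosphate] (10 mol %), 4 Å MS, CH2Cl2 (0.05 M), −20 °C; 21 added over 10 h
Reagents that add atoms: none
Why: The phosphoric acid forms a hydrogen-bonded pair with propanoic acid that also holds the aldehyde oxygen of 19; the formally divalent isocyanide carbon, acting as an acyl-anion equivalent for C4, undergoes alpha-addition of C5 and of the carboxylate oxygen through a nitrilium-like transition state to give acyl imidate 22, and a 1,4 O-to-O Mumm acyl shift then moves the propanoyl group onto the former aldehyde oxygen, so that C4-C5 and O1-C2 are formed in one operation with every atom of the three components retained. The closest known reaction type is the chiral-phosphoric-acid-catalysed enantioselective three-component Passerini reaction of aldehydes, carboxylic acids and isocyanides. No ring closes here; O1, C2, C3, C4 and C5 of ring A are only assembled as an open chain. The single new stereocentre, (R)-C5, arises from attack on the Si face of the aldehyde and is decided by the 3,3'-aryl pocket of the catalyst, because the C7 methyl branch is 1,3-remote and offers practically no bias. The step needs facial selectivity against the uncatalysed background, which dilution, low temperature and the slow feed of 21 hold down, and it needs chemoselectivity, which the substrate secures because its unhindered CH2-flanked formyl group is the only electrophile while the diene, ring B, C7 and C15 are inert to the weakly acidic medium.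

**Step 12**
Reactants: 23 (2R,4R,5E,7E,12R)-15-(furan-3-yl)-1-(4-methoxyanilino)-4,8,12-trimethyl-1-oxopentadeca-5,7-dien-2-yl propanoate
Product: 24 tert-butyl N-(4-methoxyphenyl)-N-[(2R,4R,5E,7E,12R)-15-(furan-3-yl)-4,8,12-trimethyl-2-(propanoyloxy)pentadeca-5,7-dienoyl]carbamate
Conditions: Boc2O, DMAP (20 mol %), MeCN, rt
Reagents that add atoms: di-tert-butyl dicarbonate, CC(C)(C)OC(=O)OC(=O)OC(C)(C)C
Why: DMAP-catalysed N-tert-butoxycarbonylation of a secondary anilide is the standard way to turn such an amide into an acyl donor, and the mild nucleophilic catalyst should not disturb C5.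

**Step 13**
Reactants: 24 tert-butyl N-(4-methoxyphenyl)-N-[(2R,4R,5E,7E,12R)-15-(furan-3-yl)-4,8,12-trimethyl-2-(propanoyloxy)pentadeca-5,7-dienoyl]carbamate
Product: 27 (5R)-5-[(2R,3E,5E,10R)-13-(furan-3-yl)-2,6,10-trimethyltrideca-3,5-dien-1-yl]-4-hydroxy-3-methylfuran-2(5H)-one, via lithium enolate 25 (not isolated), via lithium tetronate 26 (not isolated)
Conditions: LiN(SiMe3)2 (2.5 equiv), THF, −78 to −40 °C; cold 0.5 M HCl
Reagents that add atoms: none
Why: Proposed new method: the Boc group twists the anilide out of conjugation and makes C4 an imide-like acyl donor, so lithium enolate 25, formed by kinetic deprotonation of the unhindered propionate CH2 (removal of the C5 proton is held back by 1,3-strain between the two C5 substituents and the N(Boc)aryl group), should add 5-exo-trig to C4 and expel the stabilised carbamate anion, after which irreversible deprotonation to tetronate 26 drives the closure of ring A and protects C5 until the acidic quench; the closest known reaction types are the Dieckmann closure of alpha-acyloxy esters to tetronic acids, the Ugi-Dieckmann route to tetramic acids and the C-acylation of lithium ester enolates by N-Boc amides and lactams.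

**Compound list**

1 | (S)-citronellyl bromide, (6S)-8-bromo-2,6-dimethyloct-2-ene | C[C@@H](CCC=C(C)C)CCBr | starting material
2 | 1-(trimethylsilyl)propyne | CC#C[Si](C)(C)C | starting material
3 | 3-lithio-1-(trimethylsilyl)propyne | [Li]CC#C[Si](C)(C)C | intermediate
4 | [(6R)-6,10-dimethylundec-9-en-1-yn-1-yl]trimethylsilane | C[C@@H](CCC=C(C)C)CCCC#C[Si](C)(C)C | intermediate
5 | (4R)-4-methyl-9-(trimethylsilyl)non-8-ynal | C[C@@H](CCC=O)CCCC#C[Si](C)(C)C | intermediate
6 | (4R)-4-methyl-9-(trimethylsilyl)non-8-yn-1-ol | C[C@@H](CCCO)CCCC#C[Si](C)(C)C | intermediate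
7 | [(6R)-9-iodo-6-methylnon-1-yn-1-yl]trimethylsilane | C[C@@H](CCCI)CCCC#C[Si](C)(C)C | intermediate
8 | 3-bromofuran | Brc1ccoc1 | starting material
9 | iodo[(4R)-4-methyl-9-(trimethylsilyl)non-8-yn-1-yl]zinc | C[C@@H](CCC[Zn]I)CCCC#C[Si](C)(C)C | intermediate
10 | [(6S)-9-(furan-3-yl)-6-methylnon-1-yn-1-yl]trimethylsilane (same spatial arrangement at C15; the silylalkyne arm outranks the furyl arm) | C[C@@H](CCCc1ccoc1)CCCC#C[Si](C)(C)C | intermediate
11 | 3-[(4R)-4-methylnon-8-yn-1-yl]furan | C[C@@H](CCCc1ccoc1)CCCC#C | intermediate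
12 | (2R)-4-methoxy-2-methyl-4-oxobutanoic acid | COC(=O)C[C@@H](C)C(=O)O | starting material
13 | methyl (3R)-4-hydroxy-3-methylbutanoate | COC(=O)C[C@@H](C)CO | intermediate
14 | methyl (3R)-3-methyl-4-oxobutanoate | COC(=O)C[C@@H](C)C=O | intermediate
15 | methyl (3R,4E)-5-iodo-3-methylpent-4-enoate | COC(=O)C[C@@H](C)/C=C/I | intermediate
16 | [(1E,6S)-9-(furan-3-yl)-2,6-dimethylnon-1-en-1-yl]dimethylalane (same spatial arrangement at C15) | C[C@@H](CCCc1ccoc1)CCC/C(C)=C/[Al](C)C | intermediate
17 | methyl (3R,4E,6E,11R)-14-(furan-3-yl)-3,7,11-trimethyltetradeca-4,6-dienoate | COC(=O)C[C@@H](C)/C=C/C=C(\C)CCC[C@@H](C)CCCc1ccoc1 | intermediate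
18 | {[(3R,4E,6E,11R)-14-(furan-3-yl)-1-methoxy-3,7,11-trimethyltetradeca-4,6-dien-1-yl]oxy}diisobutylalane (hemiacetal carbon undefined) | COC(O[Al](CC(C)C)CC(C)C)C[C@@H](C)/C=C/C=C(\C)CCC[C@@H](C)CCCc1ccoc1 | intermediate
19 | (3R,4E,6E,11R)-14-(furan-3-yl)-3,7,11-trimethyltetradeca-4,6-dienal | O=CC[C@@H](C)/C=C/C=C(\C)CCC[C@@H](C)CCCc1ccoc1 | intermediate
20 | propanoic acid | CCC(=O)O | starting material
21 | 4-methoxyphenyl isocyanide | [C-]#[N+]c1ccc(OC)cc1 | starting material
22 | propanoic (2R,4R,5E,7E,12R)-15-(furan-3-yl)-2-hydroxy-N-(4-methoxyphenyl)-4,8,12-trimethylpentadeca-5,7-dienimidic anhydride | CCC(=O)OC(=Nc1ccc(OC)cc1)[C@H](O)C[C@@H](C)/C=C/C=C(\C)CCC[C@@H](C)CCCc1ccoc1 | intermediate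
23 | (2R,4R,5E,7E,12R)-15-(furan-3-yl)-1-(4-methoxyanilino)-4,8,12-trimethyl-1-oxopentadeca-5,7-dien-2-yl propanoate | CCC(=O)O[C@H](C[C@@H](C)/C=C/C=C(\C)CCC[C@@H](C)CCCc1ccoc1)C(=O)Nc1ccc(OC)cc1 | intermediate
24 | tert-butyl N-(4-methoxyphenyl)-N-[(2R,4R,5E,7E,12R)-15-(furan-3-yl)-4,8,12-trimethyl-2-(propanoyloxy)pentadeca-5,7-dienoyl]carbamate | CCC(=O)O[C@H](C[C@@H](C)/C=C/C=C(\C)CCC[C@@H](C)CCCc1ccoc1)C(=O)N(C(=O)OC(C)(C)C)c1ccc(OC)cc1 | intermediate
25 | lithium enolate of the propanoate group of 24 (enolate geometry undefined) | [Li+].CC=C([O-])O[C@H](C[C@@H](C)/C=C/C=C(\C)CCC[C@@H](C)CCCc1ccoc1)C(=O)N(C(=O)OC(C)(C)C)c1ccc(OC)cc1 | intermediate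
26 | lithium salt of 27 (lithium tetronate) | [Li+].CC1=C([O-])[C@@H](C[C@@H](C)/C=C/C=C(\C)CCC[C@@H](C)CCCc2ccoc2)OC1=O | intermediate
27 | (5R)-5-[(2R,3E,5E,10R)-13-(furan-3-yl)-2,6,10-trimethyltrideca-3,5-dien-1-yl]-4-hydroxy-3-methylfuran-2(5H)-one, CNP0246504.1 | CC1=C(O)[C@@H](C[C@@H](C)/C=C/C=C(\C)CCC[C@@H](C)CCCc2ccoc2)OC1=O | target

**Step count**

Total steps: 13. Longest linear sequence: 10 steps (1 to 5, then 9 to 13). Fragment B takes 3 steps (6 to 8).

**Steps most likely to fail**

Step 13. The base may remove the C5 proton instead of a propionate proton, leading to epimerisation at C5 or a Chan-type acyl shift. The enolate may also fragment in a ketene-type elimination on warming before it reaches C4. The fallback uses known chemistry, sets out from 24 and returns at 27. NaOMe in MeOH at 0 °C cleaves the activated amide and the propionate of 24 together and should give methyl (2R,4R,5E,7E,12R)-15-(furan-3-yl)-2-hydroxy-4,8,12-trimethylpentadeca-5,7-dienoate F1. Propanoyl chloride and pyridine in CH2Cl2 re-acylate the hydroxyl to give methyl (2R,4R,5E,7E,12R)-15-(furan-3-yl)-4,8,12-trimethyl-2-(propanoyloxy)pentadeca-5,7-dienoate F2. The classical Dieckmann closure of this alpha-acyloxy ester with LiN(SiMe3)2 in THF at −78 °C, with methoxide as the leaving group, then leads to 27.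

Step 11. The uncatalysed Passerini reaction of an unhindered aliphatic aldehyde may run alongside the catalysed one and erode the facial selectivity at C5. The flat aryl isocyanide may also be discriminated less well by the catalyst pocket. The fallback sets out from 19 and returns at 23, and it takes the C5 configuration from separation and inversion instead of from a catalyst. The uncatalysed three-component reaction of 19, 20 and 21 (CH2Cl2, 1 M, rt) gives 23 together with its C5 epimer, (2S,4R,5E,7E,12R)-15-(furan-3-yl)-1-(4-methoxyanilino)-4,8,12-trimethyl-1-oxopentadeca-5,7-dien-2-yl propanoate F3. The two are diastereomers because C7 and C15 are fixed, so they should be separable by chromatography. K2CO3 in MeOH removes the propionate of the unwanted epimer to give (2S,4R,5E,7E,12R)-15-(furan-3-yl)-2-hydroxy-N-(4-methoxyphenyl)-4,8,12-trimethylpentadeca-5,7-dienamide F4. A Mitsunobu reaction with propanoic acid (PPh3, DIAD, THF) inverts C5 and converges on 23.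

Step 9. Methylalumination may become sluggish or regiochemically unclean if the furan oxygen ties up the zirconium-aluminium species. Methyl instead of alkenyl may be transferred to palladium, or residual alane may attack the ester. The fallback sets out from 11 (through 16) and from 13, returns at 17, and moves the fragment union from C9-C10 to C8=C9. Alkenylalane 16, made as in step 9, is treated with n-BuLi and paraformaldehyde to give (2E,7R)-10-(furan-3-yl)-3,7-dimethyldec-2-en-1-ol F5, and MnO2 in CH2Cl2 oxidises it to (2E,7R)-10-(furan-3-yl)-3,7-dimethyldec-2-enal F6. In parallel, 13 undergoes a Mitsunobu reaction with 1-phenyl-1H-tetrazole-5-thiol (PPh3, DIAD) to give methyl (3R)-3-methyl-4-[(1-phenyl-1H-tetrazol-5-yl)sulfanyl]butanoate F7. H2O2 with (NH4)6Mo7O24 in EtOH oxidises this to methyl (3R)-3-methyl-4-[(1-phenyl-1H-tetrazol-5-yl)sulfonyl]butanoate F8. A Julia-Kocienski olefination of F6 with F8 (KN(SiMe3)2, DME, −60 °C) then gives 17, and C7 is never alpha to a carbonyl on this path.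

**Further compounds**

F1 | step 13 | methyl (2R,4R,5E,7E,12R)-15-(furan-3-yl)-2-hydroxy-4,8,12-trimethylpentadeca-5,7-dienoate | COC(=O)[C@H](O)C[C@@H](C)/C=C/C=C(\C)CCC[C@@H](C)CCCc1ccoc1
F2 | step 13 | methyl (2R,4R,5E,7E,12R)-15-(furan-3-yl)-4,8,12-trimethyl-2-(propanoyloxy)pentadeca-5,7-dienoate | COC(=O)[C@H](OC(=O)CC)C[C@@H](C)/C=C/C=C(\C)CCC[C@@H](C)CCCc1ccoc1
F3 | step 11 | (2S,4R,5E,7E,12R)-15-(furan-3-yl)-1-(4-methoxyanilino)-4,8,12-trimethyl-1-oxopentadeca-5,7-dien-2-yl propanoate | CCC(=O)O[C@@H](C[C@@H](C)/C=C/C=C(\C)CCC[C@@H](C)CCCc1ccoc1)C(=O)Nc1ccc(OC)cc1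
F4 | step 11 | (2S,4R,5E,7E,12R)-15-(furan-3-yl)-2-hydroxy-N-(4-methoxyphenyl)-4,8,12-trimethylpentadeca-5,7-dienamide | O[C@@H](C[C@@H](C)/C=C/C=C(\C)CCC[C@@H](C)CCCc1ccoc1)C(=O)Nc1ccc(OC)cc1
F5 | step 9 | (2E,7R)-10-(furan-3-yl)-3,7-dimethyldec-2-en-1-ol | C[C@@H](CCCc1ccoc1)CCC/C(C)=C/CO
F6 | step 9 | (2E,7R)-10-(furan-3-yl)-3,7-dimethyldec-2-enal | C[C@@H](CCCc1ccoc1)CCC/C(C)=C/C=O
F7 | step 9 | methyl (3R)-3-methyl-4-[(1-phenyl-1H-tetrazol-5-yl)sulfanyl]butanoate | COC(=O)C[C@@H](C)CSc1nnnn1-c1ccccc1
F8 | step 9 | methyl (3R)-3-methyl-4-[(1-phenyl-1H-tetrazol-5-yl)sulfonyl]butanoate | COC(=O)C[C@@H](C)CS(=O)(=O)c1nnnn1-c1ccccc1
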